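(All runs are simulated with constants of no real substance; the scatter is artificial.)

- beta: left-handed substrate 20 mM; right-handed substrate 20 mM; gas 11 mM (held); free catalyst 0.1 mol%; run made earlier
- flask: left-handed substrate 20 mM; gas 11 mM (held); free catalyst 0.2 mol%; right-handed substrate 20 mM; time 3.0 min

- beta (time / s: right-handed substrate / %, left-handed substrate / %): 10.0: 48.8, 42.7; 12.0: 49.7, 43.4; 20.0: 48.1, 35.5

(scatter of a reading: 1 percentage point)

- free catalyst is single-handed; left-handed substrate and right-handed substrate are mirror images of each other, charged as a racemate, each of them at the stated concentration
- at the start none of the gas is in solution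
- no earlier run changes the charge of free catalyst; that part of a forecast is a guess

- whether the excess of right-handed substrate over left-handed substrate among what is left of the two reaches 80% by 3.0 min (yes / no)
- the highest excess of right-handed substrate over left-handed substrate among what is left of the two up to 3.0 min

Minutes. At early times the beta run opened the talk: by 20.0 s left-handed substrate stood at 35.5% and right-handed substrate at 48.1%. One member read from these a selectivity factor of 8.84. Another objected that this reading is loose, since the right-handed loss of 1.9 percentage points lies close to a reading's scatter of 1 point.

I proposed to work from the crossing instead. The excess is the difference of c(right-handed substrate) and c(left-handed substrate) over their sum, so it reaches 80% when c(left-handed substrate)/c(right-handed substrate) falls to the crossing ratio, one minus the excess over one plus the excess: 0.111. In the beta run the logarithm of c(right-handed substrate)/c(left-handed substrate) reads as growing on average at 0.0152 s⁻¹ up to the last reading. A member warned that no run varies the catalyst, so taking twice that pace for the flask is a guess. On that guess I reckoned the flask would cross at 1.21 min, earlier than the 3.0 min allowed, and would stand near 99.2% at the end.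

The forecast said yes, with a top of 98% (range 86% to 100%), reasoning from “Doubling the catalyst, if the rate is proportional”.

The flask gave yes, with a top of 100%.

    reagent + free catalyst → spent catalyst B (k = 0.566 M⁻¹ s⁻¹)
    reagent + catalyst intermediate A → free catalyst + left-handed product (k = 2680 M⁻¹ s⁻¹)
    free catalyst → spent catalyst A (k = 0.00251 s⁻¹)
    gas ⇌ reagent, rate k4*(csat - [reagent]) (kL = 0.193 s⁻¹)
    free catalyst + right-handed substrate ⇌ catalyst intermediate B (K = 52.9 M⁻¹, k = 14100 M⁻¹ s⁻¹)
    reagent + catalyst intermediate B → free catalyst + right-handed product (k = 1010 M⁻¹ s⁻¹)
    free catalyst + left-handed substrate ⇌ catalyst intermediate A (K = 520 M⁻¹, k = 31300 M⁻¹ s⁻¹)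

The flask crossed at 0.658 min, earlier than my 1.21 min and well inside the 3.0 min. Right-handed substrate then stood at 44.5% of the two substrates charged together. The crossing ratio puts left-handed substrate at 4.94% of the same charge at that moment, so 50.6% of the two together had reacted.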